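The route closes ring C (C8, C9, C11–C14) last, through the C12–C13 bond. The key step exploits the local mirror symmetry of the spiro ring D: its two arms (C14–C13 and C15–C16) are interchangeable, because the C13/C16 α-silyloxy ketone reacts through a single enediolate, so C8 is not yet a fixed stereocentre. C9 holds a 2-tosyloxyethyl arm (C11–C12) on one face of ring B. Intramolecular enolate C-alkylation therefore desymmetrises ring D and creates, in one operation, ring C, the quaternary spiro carbon C8 and the bridgehead carbinol C13, leaving C16 as the ketone for methylenation. The other stereocentres are relayed from C9, set once with an oxazolidinone auxiliary.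

Key step: step 14

Remark (assumption): gibberellane numbering is used throughout (C7 on C6, C18/C19 on C4, C20 on C10, C17 = exocyclic CH2); the target is taken exactly as drawn, i.e. rings A/B cis-fused with H5, H9, C20, the C7 ester and C15 on one face of ring B (lower face) and C1, C4, C11 and C14 on the other (upper face); 1, 2, 6 and all reagents are taken as commercial; 21–23 are carried as the convergent mixture of ring-D isomers and drawn with the ring-D centres undefined.

Step 1
Reactants: 1 cyclopent-3-ene-1-carbaldehyde; 2 methyl bromoacetate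
Product: 5 methyl 2-(1-formylcyclopent-3-en-1-yl)acetate, via pyrrolidine enamine 3 (not isolated), via alkylated iminium bromide 4 (not isolated)
Conditions: pyrrolidine (1.2 equiv), toluene, 4 Å molecular sieves, 25 °C; then 2, MeCN, 60 °C; then aq. AcOH/NaOAc, 25 °C
Reagents that add atoms: water, O
Why: Stork enamine alkylation, in which the α-branched aldehyde can form only one enamine and is C-alkylated by the activated bromide to give the quaternary carbon (future C8) before hydrolysis; no stereocentre arises because the cyclopentene is symmetric.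

Step 2
Reactants: 6 (S)-4-benzyl-3-(chloroacetyl)oxazolidin-2-one
Product: 7 diethyl {2-[(S)-4-benzyl-2-oxooxazolidin-3-yl]-2-oxoethyl}phosphonate
Conditions: P(OEt)3 (neat), 120 °C
Reagents that add atoms: triethyl phosphite, CCOP(OCC)OCC
Why: Michaelis–Arbuzov reaction of the activated α-chloro imide, which leaves the auxiliary stereocentre untouched.

Step 3
Reactants: 5 methyl 2-(1-formylcyclopent-3-en-1-yl)acetate; 7 diethyl {2-[(S)-4-benzyl-2-oxooxazolidin-3-yl]-2-oxoethyl}phosphonate
Product: 8 (S)-4-benzyl-3-{(E)-3-[1-(2-methoxy-2-oxoethyl)cyclopent-3-en-1-yl]prop-2-enoyl}oxazolidin-2-one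
Conditions: LiCl, i-Pr2NEt, MeCN, 25 °C
Reagents that add atoms: none
Why: Horner–Wadsworth–Emmons olefination under mild amine/LiCl conditions, the non-enolisable neopentyl aldehyde giving the (E)-enoyl imide.

Step 4
Reactants: 8 (S)-4-benzyl-3-{(E)-3-[1-(2-methoxy-2-oxoethyl)cyclopent-3-en-1-yl]prop-2-enoyl}oxazolidin-2-one
Product: 9 (S)-4-benzyl-3-{(3R)-3-[1-(2-methoxy-2-oxoethyl)cyclopent-3-en-1-yl]pent-4-enoyl}oxazolidin-2-one
Conditions: CH2=CHMgBr (2 equiv), CuBr·SMe2 (0.3 equiv), THF/Me2S, −78 → −20 °C; aq. NH4Cl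
Reagents that add atoms: vinylmagnesium bromide, C=C[Mg]Br
Why: copper-catalysed conjugate addition to the magnesium-chelated s-cis enoyl imide, the vinyl group entering the β-carbon on the face opposite the auxiliary benzyl group and so setting C9, the only stereocentre of the route that is controlled by a reagent.

Step 5
Reactants: 9 (S)-4-benzyl-3-{(3R)-3-[1-(2-methoxy-2-oxoethyl)cyclopent-3-en-1-yl]pent-4-enoyl}oxazolidin-2-one
Product: 10 the 2-(dimethoxymethyl) derivative of 9 (acetal carbon = C5, on C10, the carbon α to the imide carbonyl; new centre anti to the auxiliary benzyl, C9 unchanged)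
Conditions: TiCl4 (1.05 equiv), i-Pr2NEt, CH2Cl2, −78 °C; then HC(OMe)3, −78 → 0 °C
Reagents that add atoms: trimethyl orthoformate, COC(OC)OC
Why: soft enolisation enolises only the imide and not the methyl ester, and the chelated (Z)-titanium enolate is alkylated by the dimethoxycarbenium ion (Mukaiyama-type acetal alkylation) anti to the benzyl group, which installs C5 at the aldehyde oxidation level; the C10 centre is planarised again in step 8.

Step 6
Reactants: 10 the 2-(dimethoxymethyl) derivative of 9
Product: 11 benzyl 2-(dimethoxymethyl)-3-[1-(2-methoxy-2-oxoethyl)cyclopent-3-en-1-yl]pent-4-enoate (C9 and C10 as in 10)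
Conditions: BnOH, n-BuLi (1.5 equiv LiOBn), THF, −78 → 0 °C; aq. NH4Cl
Reagents that add atoms: benzyl alcohol, OCc1ccccc1
Why: transesterification of the imide by lithium benzyloxide at the exocyclic carbonyl, which is much faster than exchange at the neopentyl-type methyl ester, releases the auxiliary and leaves C9 untouched.

Step 7
Reactants: 11 benzyl 2-(dimethoxymethyl)-3-[1-(2-methoxy-2-oxoethyl)cyclopent-3-en-1-yl]pent-4-enoate
Product: 13 dibenzyl (E)-4-{1-[1-(2-methoxy-2-oxoethyl)cyclopent-3-en-1-yl]prop-2-en-1-yl}pent-2-enedioate (C9 as in 9, C10 epimers), via α-formyl ester 12 (not isolated)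
Conditions: 1 M HCl, THF, 25 °C; extraction; then Ph3P=CHCO2Bn, CH2Cl2, 25 °C
Reagents that add atoms: benzyl (triphenylphosphoranylidene)acetate, O=C(OCc1ccccc1)C=P(c1ccccc1)(c1ccccc1)c1ccccc1
Why: acetal hydrolysis gives the β-aldehydo ester, whose aldehyde tautomer undergoes Wittig olefination with the stabilised, non-basic ylide to the (E)-glutaconate, in which C10 is a doubly activated CH whose configuration is immaterial.

Step 8
Reactants: 13 dibenzyl (E)-4-{1-[1-(2-methoxy-2-oxoethyl)cyclopent-3-en-1-yl]prop-2-en-1-yl}pent-2-enedioate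
Product: 15 dibenzyl 3-{1-[1-(2-methoxy-2-oxoethyl)cyclopent-3-en-1-yl]prop-2-en-1-yl}cyclohex-1-ene-1,3-dicarboxylate (ring A; quaternary C10 with C1 on the side of the vinyl group, C9 and C10 as in the target), via C4-alkylated chloride 14 (not isolated)
Conditions: Br(CH2)3Cl (1.1 equiv), Cs2CO3 (2.5 equiv), NaI (0.2 equiv), DMF, 0 → 50 °C
Reagents that add atoms: 1-bromo-3-chloropropane, ClCCCBr
Why: double C-alkylation of the glutaconate (vinylogous malonate) anion, first at the unhindered C4 terminus and then by 6-(enolendo)-exo-tet closure at C10, where C1 attacks the planar carbon anti to the bulky C8 substituent of C9 while H9 eclipses the C20 ester (allylic 1,3-strain), setting the quaternary C10 with C1 on the side of C11 and C20 on the side of H9.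

Step 9
Reactants: 15 dibenzyl 3-{1-[1-(2-methoxy-2-oxoethyl)cyclopent-3-en-1-yl]prop-2-en-1-yl}cyclohex-1-ene-1,3-dicarboxylate
Product: 17 spiro tricycle: cis-fused rings A/B with ring D (cyclopent-3-ene) spiro at C8; 7-methyl 19,20-dibenzyl triester with vinyl on C9 (C1, C4 and vinyl on the upper face of ring B; H5, H9, C20 and C7 on the lower face; C18 syn to H5), via cyclised lithium enolate 16 (not isolated)
Conditions: LiN(i-Pr)2 (1.1 equiv), THF, −78 → −20 °C; then MeI, DMPU, −78 → 0 °C
Reagents that add atoms: iodomethane, CI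
Why: tandem Michael addition–enolate alkylation, in which the C6 ester enolate (the only acidic site) adds 5-exo-trig to C5 on the face carrying the C9–C8 tether, forcing the cis ring fusion and leaving the epimerisable C7 ester trans to C4, and the exocyclic C4 enolate is then methylated opposite the new C5–C6 bond to give the quaternary C4 with C18 syn to H5.

Step 10
Reactants: 17 spiro tricycle with vinyl on C9
Product: 19 primary alcohol (C12–OH; C9 now bears CH2CH2OH, all else as 17), via B-alkyl-9-BBN adduct 18 (not isolated)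
Conditions: 9-BBN (1.2 equiv), THF, 0 → 25 °C; then 30% H2O2, pH 7 phosphate buffer, 0 → 25 °C
Reagents that add atoms: hydrogen peroxide, OO
Why: anti-Markovnikov hydroboration–oxidation, 9-BBN reacting far faster with the monosubstituted vinyl group than with the cis-disubstituted ring-D alkene, and buffered oxidation sparing the esters.

Step 11
Reactants: 19 primary alcohol (C12–OH)
Product: 20 C12 p-toluenesulfonate of 19
Conditions: TsCl, Et3N, DMAP (cat.), CH2Cl2, 0 → 25 °C
Reagents that add atoms: 4-toluenesulfonyl chloride, Cc1ccc(cc1)S(Cl)(=O)=O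
Why: sulfonylation of the unhindered primary alcohol turns C12 into the electrophile for ring closure.

Step 12
Reactants: 20 C12 p-toluenesulfonate
Product: 21 ring-D ketol (2-hydroxycyclopentanone spiro at C8; mixture of the four ring-D isomers; all other centres as 20)
Conditions: RuCl3 (1 mol %), Oxone (2KHSO5·KHSO4·K2SO4), NaHCO3, EtOAc/MeCN/H2O, 25 °C, short reaction time
Reagents that add atoms: potassium peroxymonosulfate (active component of Oxone), [K+].[O-]S(=O)(=O)OO
Why: RuO4-catalysed ketohydroxylation converts the only remaining alkene directly into the acyloin, and the regio- and stereoisomers formed are immaterial because they share one enediolate in step 14.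

Step 13
Reactants: 21 ring-D ketol mixture
Product: 22 triethylsilyl ethers of 21 (same isomer mixture)
Conditions: Et3SiCl, imidazole, DMF, 0 → 25 °C
Reagents that add atoms: chlorotriethylsilane, CC[Si](Cl)(CC)CC
Why: silylation of the secondary ketol hydroxyl prevents alkoxide chemistry (ketol shifts, O-alkylation) in the enolate step and provides the silyl group that later protects the bridgehead hydroxyl.

Step 14
Reactants: 22 triethylsilyl ethers of the ring-D ketol
Product: 24 tetracyclic 13-triethylsilyloxy-16-ketone, 7-methyl 19,20-dibenzyl triester (all seven stereocentres as in the target), via potassium enediolate 23 (not isolated)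
Conditions: KN(SiMe3)2 (1.0 equiv), THF, −78 → 25 °C
Reagents that add atoms: none
Why: KN(SiMe3)2 deprotonates the α-silyloxy ketone, and because proton exchange and 1,4 O-to-O silyl transfer interconvert all isomeric enolates of 22, they funnel into the enediolate 23, whose silyloxy-bearing carbon displaces the C12 tosylate in an intramolecular SN2 C-alkylation. The closest known reaction type is the intramolecular α-alkylation of a ketone enolate (here an acyloin-derived α-silyloxy enolate) giving a bridged bicyclo[3.2.1]octanone. Ring C is closed in the 6-(enolexo)-exo-tet mode, the C13=C16 enolate bond lying outside the new ring. C13 is set by the bridging itself, and the spiro carbon C8 becomes the quaternary stereocentre in the same event under control of C9: only the arm on the upper face (cis to C11) reaches C12 through a cis-fused chair-like transition state, whereas the other arm would need a trans-fused ring across C8–C9. The step needs C- over O-alkylation and ketone over ester enolisation, secured by six- versus seven-membered closure and by the far higher acidity of the α-silyloxy ketone than of the hindered C6–H. The carbonyl left on the other arm is C16, the handle for the final methylenation.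

Step 15
Reactants: 24 tetracyclic 13-triethylsilyloxy-16-ketone triester
Product: 25 13-triethylsilyloxy-16-oxo 19,20-dicarboxylic acid 7-methyl ester
Conditions: H2 (1 atm), 10% Pd/C, EtOAc, 25 °C
Reagents that add atoms: none
Why: hydrogenolysis of the two benzyl esters at the only stage of the route without a C=C bond, so that the hindered tertiary acids are freed while the methyl ester, ketone and silyl ether remain.

Step 16
Reactants: 25 13-triethylsilyloxy-16-oxo 19,20-diacid 7-methyl ester
Product: 27 target (13-hydroxy-16-methylene 19,20-diacid 7-methyl ester), via 13-O-silyl methylene diacid 26 (not isolated)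
Conditions: Ph3PCH3Br (6 equiv), KN(SiMe3)2 (5.8 equiv), THF, 0 → 45 °C; then Bu4NF, THF, 25 °C; dilute HCl to pH 3
Reagents that add atoms: methyltriphenylphosphonium bromide, C[P+](c1ccccc1)(c1ccccc1)c1ccccc1.[Br-]
Why: Wittig methylenation of the hindered C16 ketone with excess ylide, the acids being masked as carboxylates and the bridgehead hydroxyl as its silyl ether, followed by fluoride desilylation; no stereocentre is touched.

Compound list
1 | cyclopent-3-ene-1-carbaldehyde | O=CC1CC=CC1 | starting material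
2 | methyl bromoacetate | COC(=O)CBr | starting material
3 | 1-(cyclopent-3-en-1-ylidenemethyl)pyrrolidine | C(=C1CC=CC1)N1CCCC1 | intermediate
4 | 1-{[1-(2-methoxy-2-oxoethyl)cyclopent-3-en-1-yl]methylidene}pyrrolidinium bromide | COC(=O)CC1(C=[N+]2CCCC2)CC=CC1.[Br-] | intermediate
5 | methyl 2-(1-formylcyclopent-3-en-1-yl)acetate | COC(=O)CC1(C=O)CC=CC1 | intermediate
6 | (S)-4-benzyl-3-(chloroacetyl)oxazolidin-2-one | ClCC(=O)N1C(=O)OC[C@@H]1Cc1ccccc1 | starting material
7 | diethyl {2-[(S)-4-benzyl-2-oxooxazolidin-3-yl]-2-oxoethyl}phosphonate | CCOP(=O)(OCC)CC(=O)N1C(=O)OC[C@@H]1Cc1ccccc1 | intermediate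
8 | (S)-4-benzyl-3-{(E)-3-[1-(2-methoxy-2-oxoethyl)cyclopent-3-en-1-yl]prop-2-enoyl}oxazolidin-2-one | COC(=O)CC1(/C=C/C(=O)N2C(=O)OC[C@@H]2Cc2ccccc2)CC=CC1 | intermediate
9 | (S)-4-benzyl-3-{(3R)-3-[1-(2-methoxy-2-oxoethyl)cyclopent-3-en-1-yl]pent-4-enoyl}oxazolidin-2-one | C=C[C@H](C1(CC(=O)OC)CC=CC1)CC(=O)N2C(=O)OC[C@@H]2Cc2ccccc2 | intermediate
10 | 2-(dimethoxymethyl) derivative of 9 (C10 acetal, anti to the auxiliary benzyl) | C=C[C@H](C1(CC(=O)OC)CC=CC1)[C@H](C(OC)OC)C(=O)N2C(=O)OC[C@@H]2Cc2ccccc2 | intermediate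
11 | benzyl 2-(dimethoxymethyl)-3-[1-(2-methoxy-2-oxoethyl)cyclopent-3-en-1-yl]pent-4-enoate | C=C[C@H](C1(CC(=O)OC)CC=CC1)[C@H](C(OC)OC)C(=O)OCc2ccccc2 | intermediate
12 | benzyl 2-formyl-3-[1-(2-methoxy-2-oxoethyl)cyclopent-3-en-1-yl]pent-4-enoate (aldehyde/enol, C10 epimers) | C=C[C@H](C1(CC(=O)OC)CC=CC1)C(C=O)C(=O)OCc2ccccc2 | intermediate
13 | dibenzyl (E)-4-{1-[1-(2-methoxy-2-oxoethyl)cyclopent-3-en-1-yl]prop-2-en-1-yl}pent-2-enedioate (C10 epimers) | C=C[C@H](C1(CC(=O)OC)CC=CC1)C(C(=O)OCc2ccccc2)/C=C/C(=O)OCc2ccccc2 | intermediate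
14 | dibenzyl 4-(3-chloropropyl)-2-{1-[1-(2-methoxy-2-oxoethyl)cyclopent-3-en-1-yl]prop-2-en-1-yl}pent-2-enedioate (C4 epimers) | C=C[C@H](C1(CC(=O)OC)CC=CC1)C(C(=O)OCc2ccccc2)=CC(CCCCl)C(=O)OCc2ccccc2 | intermediate
15 | dibenzyl 3-{1-[1-(2-methoxy-2-oxoethyl)cyclopent-3-en-1-yl]prop-2-en-1-yl}cyclohex-1-ene-1,3-dicarboxylate (ring A; C9, C10 as in the target) | C=C[C@H](C1(CC(=O)OC)CC=CC1)[C@@]2(C(=O)OCc3ccccc3)CCCC(C(=O)OCc3ccccc3)=C2 | intermediate
16 | lithium C4 ester enolate of the ring-B-closed triester | C=C[C@H]2[C@@]1(C(=O)OCc4ccccc4)CCCC(=C([O-])OCc4ccccc4)[C@H]1[C@H](C(=O)OC)C23CC=CC3.[Li+] | intermediate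
17 | spiro tricycle (rings A, B, D), 7-methyl 19,20-dibenzyl triester, vinyl on C9 | C=C[C@H]2[C@@]1(C(=O)OCc4ccccc4)CCC[C@@](C)(C(=O)OCc4ccccc4)[C@H]1[C@H](C(=O)OC)C23CC=CC3 | intermediate
18 | B-alkyl-9-borabicyclo[3.3.1]nonane adduct of 17 (boron on C12) | C1CCC2CCCC(C1)B2CC[C@H]5[C@@]6(C(=O)OCc4ccccc4)CCC[C@@](C)(C(=O)OCc4ccccc4)[C@H]6[C@H](C(=O)OC)C57CC=CC7 | intermediate
19 | primary alcohol (C12–OH) | OCC[C@H]2[C@@]1(C(=O)OCc4ccccc4)CCC[C@@](C)(C(=O)OCc4ccccc4)[C@H]1[C@H](C(=O)OC)C23CC=CC3 | intermediate
20 | C12 p-toluenesulfonate | Cc1ccc(cc1)S(=O)(=O)OCC[C@H]2[C@@]1(C(=O)OCc4ccccc4)CCC[C@@](C)(C(=O)OCc4ccccc4)[C@H]1[C@H](C(=O)OC)C23CC=CC3 | intermediate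
21 | ring-D ketol tosylate (mixture of ring-D isomers) | Cc1ccc(cc1)S(=O)(=O)OCC[C@H]2[C@@]1(C(=O)OCc4ccccc4)CCC[C@@](C)(C(=O)OCc4ccccc4)[C@H]1[C@H](C(=O)OC)C23CC(=O)C(O)C3 | intermediate
22 | ring-D triethylsilyloxy ketone tosylate (mixture of ring-D isomers) | Cc1ccc(cc1)S(=O)(=O)OCC[C@H]2[C@@]1(C(=O)OCc4ccccc4)CCC[C@@](C)(C(=O)OCc4ccccc4)[C@H]1[C@H](C(=O)OC)C23CC(=O)C(O[Si](CC)(CC)CC)C3 | intermediate
23 | potassium enediolate mono(triethylsilyl) ether of ring D | Cc1ccc(cc1)S(=O)(=O)OCC[C@H]2[C@@]1(C(=O)OCc4ccccc4)CCC[C@@](C)(C(=O)OCc4ccccc4)[C@H]1[C@H](C(=O)OC)C23CC([O-])=C(O[Si](CC)(CC)CC)C3.[K+] | intermediate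
24 | tetracyclic 13-triethylsilyloxy-16-ketone, 7-methyl 19,20-dibenzyl triester | O=C1C[C@]23C[C@@]1(O[Si](CC)(CC)CC)CC[C@H]2[C@@]1(C(=O)OCc4ccccc4)CCC[C@@](C)(C(=O)OCc4ccccc4)[C@H]1[C@@H]3C(=O)OC | intermediate
25 | 13-triethylsilyloxy-16-oxo 19,20-diacid 7-methyl ester | O=C1C[C@]23C[C@@]1(O[Si](CC)(CC)CC)CC[C@H]2[C@@]1(C(=O)O)CCC[C@@](C)(C(=O)O)[C@H]1[C@@H]3C(=O)OC | intermediate
26 | 13-O-triethylsilyl ether of the target | C=C1C[C@]23C[C@@]1(O[Si](CC)(CC)CC)CC[C@H]2[C@@]1(C(=O)O)CCC[C@@](C)(C(=O)O)[C@H]1[C@@H]3C(=O)OC | intermediate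
27 | target, 13-hydroxy-16-methylene 19,20-diacid 7-methyl ester | C=C1C[C@]23C[C@@]1(O)CC[C@H]2[C@@]1(C(=O)O)CCC[C@@](C)(C(=O)O)[C@H]1[C@@H]3C(=O)OC | target

Total step count: 16. Longest linear sequence: 15 steps (steps 1 and 3–16; step 2 is a one-step side branch).

Steps most likely to fail

Step 14 (key step). The O-to-O silyl transfer or the enolate equilibration may be too slow, so that O-alkylation, elimination of the tosylate or enolisation at C6 (which would then attack C12) competes with the desired closure. The fallback sets out from 21 and returns at 24. The ketol mixture 21 is oxidised with Dess–Martin periodinane to the single, locally symmetric tosyloxy dione F8. Reductive silylation (Zn, Et3SiCl, THF) gives the bis(triethylsilyl) enediol ether F9. Anhydrous fluoride (Bu4N[Ph3SiF2], THF, 50 °C) then cleaves one O–Si bond, and the enolate freed without any Brønsted base should close ring C to 24.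

Step 8. The first alkylation may occur at the substituted C10 terminus, or the ring closure may lose facial control at C10 if the anion does not adopt the conformation with H9 eclipsing the ester. The fallback sets out from 9 and returns at 15; it quaternises C10 through a chelated ester enolate and closes ring A by olefination. Soft enolisation of 9 (TiCl4, i-Pr2NEt) and trapping with s-trioxane gives the hydroxymethyl imide F1. LiOBn gives the benzyl β-hydroxy ester F2. Its alkoxide-directed dianion (LiN(i-Pr)2, 2.2 equiv) is alkylated with 1-chloro-3-iodopropane anti to the C8 substituent to give the quaternary chloropropyl hydroxy ester F3. Alkylation of benzyl (diethoxyphosphoryl)acetate with F3 (Cs2CO3, NaI, DMF) gives the hydroxy phosphonate F4. Dess–Martin oxidation gives the aldehyde phosphonate F5, and intramolecular Horner–Wadsworth–Emmons reaction (LiCl, DBU, MeCN) closes ring A to 15.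

Step 9. The conjugate addition joins two neopentyl-type carbons and may be slow, proton transfer between the ester enolates may divert the methylation to C6, and the methyl group may enter from the wrong face of C4. The fallback sets out from 15 and returns at 17; it separates ring closure from quaternisation and activates the acceptor instead of the donor. Compound 15 is converted (LiN(i-Pr)2, Me3SiCl, −78 °C) into the silyl ketene acetal F6. A Lewis-acid-promoted intramolecular Mukaiyama–Michael reaction (Me3SiOTf, CH2Cl2, −78 °C, aqueous work-up) gives the C4–H tricyclic triester F7. Kinetic deprotonation at the less hindered C4–H and methylation (LiN(i-Pr)2; MeI, DMPU) then gives 17.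

Further compounds
F1 | step 8 | (S)-4-benzyl-3-{2-(hydroxymethyl)-3-[1-(2-methoxy-2-oxoethyl)cyclopent-3-en-1-yl]pent-4-enoyl}oxazolidin-2-one | C=C[C@H](C1(CC(=O)OC)CC=CC1)[C@H](CO)C(=O)N2C(=O)OC[C@@H]2Cc2ccccc2
F2 | step 8 | benzyl 2-(hydroxymethyl)-3-[1-(2-methoxy-2-oxoethyl)cyclopent-3-en-1-yl]pent-4-enoate | C=C[C@H](C1(CC(=O)OC)CC=CC1)[C@H](CO)C(=O)OCc2ccccc2
F3 | step 8 | benzyl 2-(3-chloropropyl)-2-(hydroxymethyl)-3-[1-(2-methoxy-2-oxoethyl)cyclopent-3-en-1-yl]pent-4-enoate | C=C[C@H](C1(CC(=O)OC)CC=CC1)[C@@](CCCCl)(CO)C(=O)OCc2ccccc2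
F4 | step 8 | hydroxy phosphonate (C4 carries P(O)(OEt)2 and CO2Bn) | C=C[C@H](C1(CC(=O)OC)CC=CC1)[C@@](CCCC(C(=O)OCc2ccccc2)P(=O)(OCC)OCC)(CO)C(=O)OCc2ccccc2
F5 | step 8 | aldehyde phosphonate | C=C[C@H](C1(CC(=O)OC)CC=CC1)[C@@](CCCC(C(=O)OCc2ccccc2)P(=O)(OCC)OCC)(C=O)C(=O)OCc2ccccc2
F6 | step 9 | trimethylsilyl ketene acetal of the C7 methyl ester of 15 | C=C[C@H](C1(C=C(OC)O[Si](C)(C)C)CC=CC1)[C@@]2(C(=O)OCc3ccccc3)CCCC(C(=O)OCc3ccccc3)=C2
F7 | step 9 | C4–H tricyclic triester (C4 epimers) | C=C[C@H]2[C@@]1(C(=O)OCc4ccccc4)CCCC(C(=O)OCc4ccccc4)[C@H]1[C@H](C(=O)OC)C23CC=CC3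
F8 | step 14 | ring-D 1,2-dione tosylate | Cc1ccc(cc1)S(=O)(=O)OCC[C@H]2[C@@]1(C(=O)OCc4ccccc4)CCC[C@@](C)(C(=O)OCc4ccccc4)[C@H]1[C@H](C(=O)OC)C23CC(=O)C(=O)C3
F9 | step 14 | ring-D bis(triethylsilyl) enediol ether tosylate | Cc1ccc(cc1)S(=O)(=O)OCC[C@H]2[C@@]1(C(=O)OCc4ccccc4)CCC[C@@](C)(C(=O)OCc4ccccc4)[C@H]1[C@H](C(=O)OC)C23CC(O[Si](CC)(CC)CC)=C(O[Si](CC)(CC)CC)C3
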